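**Plan**

- Retrosynthesis: the benzyl ether comes off last. Ring A is cut at C4a–C5 (retro-benzannulation to a 4-methoxy-4-pyranonylcyclobutenone). Then the carbinol O–Me bond, the C8–C8a bond (pyranonyllithium plus methyl semisquarate) and the C2–C1' bond (Suzuki coupling) are cut.
- Forward: ring C is bought as 3-hydroxy-4H-pyran-4-one, brominated at C2, benzylated and arylated (ring B attached). The four-membered ring from dimethyl squarate is joined at the pyranone C6, ring A is closed thermally, and the benzyl group is removed.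
- Enabling feature: ring A has para oxygens at C5 (OH, peri to the C4 carbonyl) and C8 (OMe), methoxy at C7 and hydrogen at C6, and shares C4a–C8a with the pyranone, with O1 on C8a. A 3-methoxy-4-alkoxy-2-unsubstituted cyclobutenone gives exactly this pattern when the alkene on its C4 is the CH=C(O) bond of a 4-pyranone.
- The carbinol is methylated before thermolysis, so ring A forms with the C8 methoxy in place and only the chelated C5 phenol free.
- Stereochemistry: the target has no stereocentre. The only one on the way (the cyclobutenone carbinol carbon, racemic) is lost in the ring opening.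

Key step: step 8

**Route**

Step 1
Reactants: 1 3-hydroxy-4H-pyran-4-one (pyromeconic acid)
Product: 2 2-bromo-3-hydroxy-4H-pyran-4-one
Conditions: NBS (1.0 equiv), MeCN, 0 °C to rt
Reagents that add atoms: N-bromosuccinimide, O=C1CCC(=O)N1Br
Why: Electrophilic bromination of the enol should occur at C2, the carbon ortho to the hydroxyl, which is where 3-hydroxy-4-pyranones take halogen, Mannich and aldol electrophiles.

Step 2
Reactants: 2 2-bromo-3-hydroxy-4H-pyran-4-one
Product: 3 3-(benzyloxy)-2-bromo-4H-pyran-4-one
Conditions: BnBr, K2CO3, DMF, 50 °C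
Reagents that add atoms: benzyl bromide, BrCc1ccccc1
Why: Williamson etherification of the acidic enolic hydroxyl should be clean, since carbonate in DMF does not displace the vinylic bromide.

Step 3
Reactants: 3 3-(benzyloxy)-2-bromo-4H-pyran-4-one; 4 (3,4,5-trimethoxyphenyl)boronic acid
Product: 5 3-(benzyloxy)-2-(3,4,5-trimethoxyphenyl)-4H-pyran-4-one
Conditions: Pd(PPh3)4 (5 mol %), K2CO3, 1,4-dioxane–H2O, 80 °C
Reagents that add atoms: none
Why: Suzuki–Miyaura coupling should work because zerovalent palladium inserts readily into the C–Br bond at the β-position of the enone (a vinylogous acyl bromide), the electron-rich boronic acid transmetalates easily, and the mild carbonate base spares the pyranone ring.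

Step 4
Reactants: 6 dimethyl squarate (3,4-dimethoxycyclobut-3-ene-1,2-dione)
Product: 7 4-hydroxy-2,3-dimethoxycyclobut-2-en-1-one (racemic)
Conditions: LiAlH(OtBu)3 (1.05 equiv), THF, −78 °C to −20 °C; then cold 1 M HCl
Reagents that add atoms: none
Why: The hindered alkoxyaluminium hydride should reduce one carbonyl of the symmetrical dione by 1,2-addition and stop there, as established for dialkyl squarates; the new stereocentre is racemic and is lost in the next step.

Step 5
Reactants: 7 4-hydroxy-2,3-dimethoxycyclobut-2-en-1-one (racemic)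
Product: 8 3-methoxycyclobut-3-ene-1,2-dione (methyl semisquarate)
Conditions: conc. HCl (cat.), CH2Cl2, rt; used freshly
Reagents that add atoms: none
Why: Acid-catalysed ionisation of the allylic hydroxyl gives a methoxy-stabilised cyclobutenyl cation that takes up water at the methoxy-bearing terminus and expels methanol, the known 1,3-carbonyl transposition that turns reduced squarates into semisquarates.

Step 6
Reactants: 5 3-(benzyloxy)-2-(3,4,5-trimethoxyphenyl)-4H-pyran-4-one; 8 3-methoxycyclobut-3-ene-1,2-dione
Product: 10 4-[5-(benzyloxy)-4-oxo-6-(3,4,5-trimethoxyphenyl)-4H-pyran-2-yl]-4-hydroxy-3-methoxycyclobut-2-en-1-one (racemic), via 6-lithiopyranone 9 (not isolated)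
Conditions: 2,2,6,6-tetramethylpiperidine, n-BuLi, THF, 0 °C (gives LiTMP, 1.05 equiv); 5, −78 °C, 20 min; transfer onto 8 (1.3 equiv), THF, −78 °C; aq NH4Cl, −78 °C
Reagents that add atoms: none
Why: Proposed new method: the C6–H of 5 is the only vinylic C–H on the ring oxygen and is acidified by it and by the conjugated carbonyl, so the hindered, non-nucleophilic amide LiTMP should remove it kinetically at −78 °C (the benzylic OCH2, the aryl C–H and the C5–H are less acidic or slower), and the alkenyllithium 9 should add 1,2 to the more electrophilic carbonyl of 8, the one next to the methoxy-bearing carbon, because the other carbonyl is deactivated as a vinylogous ester; the closest known reactions are the C2-lithiation of chromones with lithium amides followed by carbonyl trapping, and the addition of alkenyl- and heteroaryllithiums to squarate and semisquarate esters; the carbinol stereocentre forms racemic and is of no consequence.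

Step 7
Reactants: 10 4-[5-(benzyloxy)-4-oxo-6-(3,4,5-trimethoxyphenyl)-4H-pyran-2-yl]-4-hydroxy-3-methoxycyclobut-2-en-1-one (racemic)
Product: 11 4-[5-(benzyloxy)-4-oxo-6-(3,4,5-trimethoxyphenyl)-4H-pyran-2-yl]-3,4-dimethoxycyclobut-2-en-1-one (racemic)
Conditions: MeI (excess), Ag2O, MeCN, rt, dark
Reagents that add atoms: iodomethane, CI
Why: Purdie methylation (silver oxide, iodomethane) is the standard near-neutral way to etherify the tertiary hydroxyl of 4-hydroxycyclobutenones without base-induced ring cleavage, and it should leave the pyranone carbonyl unalkylated.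

Step 8
Reactants: 11 4-[5-(benzyloxy)-4-oxo-6-(3,4,5-trimethoxyphenyl)-4H-pyran-2-yl]-3,4-dimethoxycyclobut-2-en-1-one (racemic)
Product: 14 3-(benzyloxy)-5-hydroxy-7,8-dimethoxy-2-(3,4,5-trimethoxyphenyl)-4H-chromen-4-one, via dienylketene 12 (not isolated), via 4aH-chromene-4,5-dione 13 (not isolated)
Conditions: toluene (degassed, 0.01 M), 110 °C, argon
Reagents that add atoms: none
Why: Heating should open the cyclobutenone by conrotatory 4π electrocyclic cleavage of the C(=O)–C(OMe) ring bond, with the donor methoxy on the sp3 carbon turning outward so that the pyranonyl group ends up cis to the ketene in 12. The ketene carbon then bonds to the pyranone CH carbon (the nucleophilic β-carbon of the ring enol ether) in a 6π electrocyclisation that forms C4a–C5 and closes ring A as a six-membered carbocycle (13); enolisation of the doubly activated C4a–H gives the phenol. This is the Moore rearrangement of 4-alkenyl- and 4-heteroaryl-4-alkoxycyclobutenones, here with the C5=C6 bond of a 4-pyranone as the alkene partner. No stereocentre remains in the product; the carbinol centre of 11 and the transient C4a centre of 13 are both lost. The regiochemistry is fixed by the connectivity of 11 (ketene carbon becomes C5, ring CH becomes C6, methoxy carbon C7, ether carbon C8 next to O1-bearing C8a), and closure can take place only at C5 of the pyranone because its other neighbour is the ring oxygen. The only selectivity required is outward rotation of the methoxy group, which oxygen donors on C4 of cyclobutenones show reliably, and the methyl ether also rules out lactonisation onto the ketene and gives an air-stable monophenol in place of a hydroquinone.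

Step 9
Reactants: 14 3-(benzyloxy)-5-hydroxy-7,8-dimethoxy-2-(3,4,5-trimethoxyphenyl)-4H-chromen-4-one
Product: 15 3,5-dihydroxy-7,8-dimethoxy-2-(3,4,5-trimethoxyphenyl)-4H-chromen-4-one (3,5-dihydroxy-7,8,3',4',5'-pentamethoxyflavone)
Conditions: H2 (1 atm), Pd/C (10 wt% palladium on carbon), EtOAc–MeOH, rt
Reagents that add atoms: none
Why: Catalytic hydrogenolysis should cleave the 3-O-benzyl ether selectively, as is routine for flavonol benzyl ethers, leaving the tetrasubstituted C2=C3 bond, the carbonyl and the methyl ethers untouched.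

**Compound list**

1 | 3-hydroxy-4H-pyran-4-one (pyromeconic acid) | O=c1ccocc1O | starting material
2 | 2-bromo-3-hydroxy-4H-pyran-4-one | O=c1ccoc(Br)c1O | intermediate
3 | 3-(benzyloxy)-2-bromo-4H-pyran-4-one | O=c1ccoc(Br)c1OCc1ccccc1 | intermediate
4 | (3,4,5-trimethoxyphenyl)boronic acid | COc1cc(B(O)O)cc(OC)c1OC | starting material
5 | 3-(benzyloxy)-2-(3,4,5-trimethoxyphenyl)-4H-pyran-4-one | COc1cc(-c2occc(=O)c2OCc2ccccc2)cc(OC)c1OC | intermediate
6 | dimethyl squarate (3,4-dimethoxycyclobut-3-ene-1,2-dione) | COC1=C(OC)C(=O)C1=O | starting material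
7 | 4-hydroxy-2,3-dimethoxycyclobut-2-en-1-one (racemic) | COC1=C(OC)C(O)C1=O | intermediate
8 | 3-methoxycyclobut-3-ene-1,2-dione (methyl semisquarate) | COC1=CC(=O)C1=O | intermediate
9 | [5-(benzyloxy)-4-oxo-6-(3,4,5-trimethoxyphenyl)-4H-pyran-2-yl]lithium (not isolated) | [Li]c1cc(=O)c(OCc2ccccc2)c(-c2cc(OC)c(OC)c(OC)c2)o1 | intermediate
10 | 4-[5-(benzyloxy)-4-oxo-6-(3,4,5-trimethoxyphenyl)-4H-pyran-2-yl]-4-hydroxy-3-methoxycyclobut-2-en-1-one (racemic) | O=C1C=C(OC)C1(O)c1cc(=O)c(OCc2ccccc2)c(-c2cc(OC)c(OC)c(OC)c2)o1 | intermediate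
11 | 4-[5-(benzyloxy)-4-oxo-6-(3,4,5-trimethoxyphenyl)-4H-pyran-2-yl]-3,4-dimethoxycyclobut-2-en-1-one (racemic) | O=C1C=C(OC)C1(OC)c1cc(=O)c(OCc2ccccc2)c(-c2cc(OC)c(OC)c(OC)c2)o1 | intermediate
12 | (3Z)-4-[5-(benzyloxy)-4-oxo-6-(3,4,5-trimethoxyphenyl)-4H-pyran-2-yl]-3,4-dimethoxybuta-1,3-dien-1-one (dienylketene, not isolated) | O=C=C/C(OC)=C(\c1cc(=O)c(OCc2ccccc2)c(-c2cc(OC)c(OC)c(OC)c2)o1)OC | intermediate
13 | 3-(benzyloxy)-7,8-dimethoxy-2-(3,4,5-trimethoxyphenyl)-4aH-chromene-4,5-dione (racemic, not isolated) | COC1=CC(=O)C2C(=O)C(OCc3ccccc3)=C(c3cc(OC)c(OC)c(OC)c3)OC2=C1OC | intermediate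
14 | 3-(benzyloxy)-5-hydroxy-7,8-dimethoxy-2-(3,4,5-trimethoxyphenyl)-4H-chromen-4-one | COc1cc(O)c2c(=O)c(OCc3ccccc3)c(-c3cc(OC)c(OC)c(OC)c3)oc2c1OC | intermediate
15 | 3,5-dihydroxy-7,8-dimethoxy-2-(3,4,5-trimethoxyphenyl)-4H-chromen-4-one | COc1cc(-c2oc3c(OC)c(OC)cc(O)c3c(=O)c2O)cc(OC)c1OC | target

**Step count**

Total: 9 steps. Longest linear sequence: 7 steps (steps 1, 2, 3, 6, 7, 8, 9 from compound 1); the squarate branch (steps 4 and 5) joins at step 6.

**Steps most likely to fail**

1. Step 6 (labelled step). What may go wrong: incomplete or non-regioselective deprotonation, or self-condensation and ring opening of the lithiated pyranone before it meets the dione. The fallback sets out from 5 and returns at 10, using known reaction types. Compound 5 would be zincated at C6 with TMPZnCl·LiCl in THF at 25 °C, the position next to the ring oxygen that such amide bases metalate in chromones, to give [5-(benzyloxy)-4-oxo-6-(3,4,5-trimethoxyphenyl)-4H-pyran-2-yl]zinc chloride F1. Iodolysis with I2 should give the stable 3-(benzyloxy)-6-iodo-2-(3,4,5-trimethoxyphenyl)-4H-pyran-4-one F2. Iodine–magnesium exchange with i-PrMgCl·LiCl in THF at −40 °C, which tolerates conjugated carbonyl groups, should then give [5-(benzyloxy)-4-oxo-6-(3,4,5-trimethoxyphenyl)-4H-pyran-2-yl]magnesium chloride F3. Addition of this less basic Grignard reagent to 8 at −78 °C and an NH4Cl quench should deliver 10.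

2. Step 8 (key step). What may go wrong: ring opening of the ether with insufficient outward preference of the methoxy group, or interception of the ketene (oligomerisation, acylation of the product phenol) competing with the 6π closure. The fallback sets out from 10 and returns at 14. The free carbinol 10, whose hydroxyl is the strongest outward-rotating donor of the series, would be heated in degassed toluene at 110 °C under argon. The same cascade should run through (3Z)-4-[5-(benzyloxy)-4-oxo-6-(3,4,5-trimethoxyphenyl)-4H-pyran-2-yl]-4-hydroxy-3-methoxybuta-1,3-dien-1-one F4 and 3-(benzyloxy)-8-hydroxy-7-methoxy-2-(3,4,5-trimethoxyphenyl)-4aH-chromene-4,5-dione F5 to 3-(benzyloxy)-5,8-dihydroxy-7-methoxy-2-(3,4,5-trimethoxyphenyl)-4H-chromen-4-one F6. This hydroquinone would be kept under argon and methylated with Me2SO4 (1.05 equiv) and K2CO3 in acetone. The C5 hydroxyl is hydrogen-bonded to the C4 carbonyl, so alkylation should go to the C8 hydroxyl and give 14.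

3. Step 7. What may go wrong: sluggish alkylation of the hindered tertiary hydroxyl, or cleavage of the strained carbinol on prolonged contact with silver oxide. The fallback sets out from 5 and 8 and returns at 11. The addition of step 6 would be run as before through 9, but the resulting lithium 1-[5-(benzyloxy)-4-oxo-6-(3,4,5-trimethoxyphenyl)-4H-pyran-2-yl]-2-methoxy-4-oxocyclobut-2-en-1-olate F7 would not be protonated. It would be alkylated in the same flask with MeOTf (1.1 equiv, −78 °C to −20 °C) to give 11 directly. The stoichiometry and low temperature are meant to keep the pyranone carbonyl from being methylated.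

**Further compounds**

F1 | step 6 | [5-(benzyloxy)-4-oxo-6-(3,4,5-trimethoxyphenyl)-4H-pyran-2-yl]zinc chloride | Cl[Zn]c1cc(=O)c(OCc2ccccc2)c(-c2cc(OC)c(OC)c(OC)c2)o1
F2 | step 6 | 3-(benzyloxy)-6-iodo-2-(3,4,5-trimethoxyphenyl)-4H-pyran-4-one | Ic1cc(=O)c(OCc2ccccc2)c(-c2cc(OC)c(OC)c(OC)c2)o1
F3 | step 6 | [5-(benzyloxy)-4-oxo-6-(3,4,5-trimethoxyphenyl)-4H-pyran-2-yl]magnesium chloride | Cl[Mg]c1cc(=O)c(OCc2ccccc2)c(-c2cc(OC)c(OC)c(OC)c2)o1
F4 | step 8 | (3Z)-4-[5-(benzyloxy)-4-oxo-6-(3,4,5-trimethoxyphenyl)-4H-pyran-2-yl]-4-hydroxy-3-methoxybuta-1,3-dien-1-one | O=C=C/C(OC)=C(\c1cc(=O)c(OCc2ccccc2)c(-c2cc(OC)c(OC)c(OC)c2)o1)O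
F5 | step 8 | 3-(benzyloxy)-8-hydroxy-7-methoxy-2-(3,4,5-trimethoxyphenyl)-4aH-chromene-4,5-dione (racemic) | COC1=CC(=O)C2C(=O)C(OCc3ccccc3)=C(c3cc(OC)c(OC)c(OC)c3)OC2=C1O
F6 | step 8 | 3-(benzyloxy)-5,8-dihydroxy-7-methoxy-2-(3,4,5-trimethoxyphenyl)-4H-chromen-4-one | COc1cc(O)c2c(=O)c(OCc3ccccc3)c(-c3cc(OC)c(OC)c(OC)c3)oc2c1O
F7 | step 7 | lithium 1-[5-(benzyloxy)-4-oxo-6-(3,4,5-trimethoxyphenyl)-4H-pyran-2-yl]-2-methoxy-4-oxocyclobut-2-en-1-olate (racemic) | O=C1C=C(OC)C1(O[Li])c1cc(=O)c(OCc2ccccc2)c(-c2cc(OC)c(OC)c(OC)c2)o1
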